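All runs stem from a simulated flask from invented constants; scatter was added.

| flask | left-handed substrate | right-handed substrate | reagent | free catalyst | impurity | remark | time |
|---|---|---|---|---|---|---|---|
| larch | 0.25 M | 0.25 M | 4 equiv | 2.5 mol% | 2.1 mM | run made earlier |  |
| oak | 0.25 M | 0.25 M | 4 equiv | 2.5 mol% | 3.2 mM | run made earlier |  |
| flask | 0.25 M | 0.25 M | 4.00 equiv | 2.5 mol% | 4.2 mM |  | 5.0 min |

| run | time / min | left-handed product / % | right-handed product / % |
|---|---|---|---|
| larch | 0.500 | 28.4 | 3.1 |
| larch | 1.00 | 38.9 | 7.2 |
| larch | 1.50 | 45.8 | 9.0 |
| larch | 2.50 | 54.3 | 13.0 |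
| larch | 3.00 | 56.7 | 13.5 |
| larch | 4.00 | 62.0 | 15.0 |
| oak | 0.500 | 25.7 | 3.5 |
| oak | 1.00 | 36.5 | 5.9 |
| oak | 1.50 | 42.2 | 7.9 |
| oak | 2.50 | 51.7 | 9.3 |
| oak | 3.00 | 53.8 | 11.5 |
| oak | 4.00 | 59.8 | 13.5 |

(scatter of a reading: 0.5 percentage points)

- free catalyst is single-handed; left-handed substrate and right-handed substrate are mirror images of each other, charged as a racemate, each of them at the stated concentration
- an excess is the difference of the two amounts in percent of their sum
- an excess is below zero if the other one leads

* excess of left-handed product over right-handed product in the product at 6.0 s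
* excess of left-handed product over right-handed product in the product at 5.0 min
* part of the left-handed substrate and right-handed substrate charged together that has reacted at 5.0 min

The catalyst charged is a fixed count: 2.5 mol% of 0.25 M left-handed substrate gives 6.25 mM in each of these flasks. If each impurity takes one catalyst for good, the flask keeps 2.05 mM; I call this charge minus [impurity] the catalyst margin. Larch has 4.15 mM and oak 3.05 mM.

What is the excess at 6.0 s? If both products pass through the same free catalyst, its amount cancels from their ratio. Larch and oak together read a product ratio of 8.20 at 0.500 min, which is an excess of 78.3 %; at the very start this ratio is the selectivity factor. By then larch has made more left-handed product than right-handed, thinning the left-handed substrate, so I expect slightly more at 6.0 s.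

How far does the flask get? Its margin is 0.494 of larch's, so 5.0 min should count as 2.47 min of larch; the nearest larch reading, at 2.50 min, shows 67.3 % reacted at an excess of 61.4 %. Oak tests this: its 4.00 min counts as about 3.00 min of larch, yet oak reads 3.1 percentage points further in conversion and 1.6 points higher in excess. Adding both, I commit to 70.4 % reacted at an excess of 63.0 %.

The forecast says an excess of 86 % at 6.0 s, an excess of 61 % at 5.0 min and 77 % reacted at 5.0 min, and it reckons with “Taking 2.5 mol% on 0.5 M total gives 12.5 mM catalyst”, a different count from mine.

The flask gives an excess of 78.9 % at 6.0 s, an excess of 67.0 % at 5.0 min and 71.4 % reacted at 5.0 min.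

    reagent + free catalyst + left-handed substrate → free catalyst + left-handed product (k = 370 M⁻² min⁻¹)
    reagent + free catalyst + right-handed substrate → free catalyst + right-handed product (k = 40.0 M⁻² min⁻¹)
    left-handed substrate ⇌ right-handed substrate (k = 0.220 min⁻¹)
    reagent ⇌ dormant form (K = 0.100, k = 0.460 min⁻¹)
    free catalyst + impurity → spent catalyst (k = 670 M⁻¹ min⁻¹)

At 5.00 min the flask holds 32.8 % of its catalyst free and 67.2 % spent, and the margin reckons 32.8 % free. The neighbour flask with 0.011 M of impurity has a margin of −4.75 mM, below zero, which reckons 43.2 % of its impurity left over. At 5.00 min that neighbour flask shows 43.2 % of its impurity left, free catalyst at 0 %, and 19.4 % reacted.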